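Start with the ratio.

- Monday's: left-handed substrate 20 mM; right-handed substrate 20 mM; solid reagent 45 mM; precatalyst 1 mM; run made earlier
- flask: left-handed substrate 20 mM; solid reagent 30.0 mM; precatalyst 1.0 mM; right-handed substrate 20 mM; time 12 h

Monday's run (percent of the left-handed substrate and right-handed substrate together charged)

| time / h | left-handed substrate / % | right-handed substrate / % |
|---|---|---|
| 0.667 | 49.9 | 50.4 |
| 1.33 | 47.5 | 48.9 |
| 2.00 | 47.1 | 49.4 |
| 2.50 | 45.8 | 48.3 |
| 3.00 | 44.5 | 48.2 |
| 4.00 | 42.5 | 48.4 |

(scatter of a reading: 0.5 percentage points)

- free catalyst is single-handed; left-handed substrate and right-handed substrate are mirror images of each other, charged as a racemate, each of them at the stated concentration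
- as a solid, counted per litre of solution: solid reagent
- the numbers in the tables scatter by 0.5 percentage points (one standard deviation)
- at the start none of the solid reagent is in solution
- an excess is the difference of the two amounts in percent of their sum
- an excess is below zero if the other one leads

1. part of the left-handed substrate and right-handed substrate charged together that has reacted at 12 h
2. excess of left-handed product over right-handed product in the product at 12 h
3. excess of right-handed substrate over left-handed substrate among what is left of the two at 12 h

Which concentration sets the order of each substrate's loss? I do not read that from Monday's run; I assume that each substrate falls in proportion to its own concentration, [left-handed substrate] for the one and [right-handed substrate] for the other, and that the two share every other factor of the rate, so that whatever that shared factor does in time cancels from their quotient.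

What can be read from that? The selectivity factor s, the logarithm of the part of left-handed substrate left divided by the logarithm of the part of right-handed substrate left, which the last reading of Monday's run, at 4.00 h, puts at 5.00.

How firm is that reading? Not very, since the right-handed substrate has lost 1.6 percentage points there while one reading scatters by 0.5 points, so s is a working figure with a wide margin.

And the clock, which s does not contain? That is my weak spot: I let the left-handed substrate of the new flask go on falling first-order at Monday's pace, although this flask has 30.0 mM of solid reagent where Monday's had 45 mM, and that leaves 61.4 % of it at 12 h. Then s leaves 90.7 % of the right-handed substrate, which gives my c of 24.0 %, eP of 61.2 % and eS of 19.3 %.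

The forecast says 24 %, 57 % and 18 %, and it warns that “Monday's run cannot distinguish zero-order from first-order behaviour”; my eP stands higher than its value, and my eS stands higher than its value.

The flask gives c 17.1 %, eP 62.1 % and eS 12.8 %.

    partner + free catalyst + left-handed substrate → free catalyst + left-handed product (k = 16.0 L² mol⁻² s⁻¹)
    precatalyst ⇌ free catalyst (K = 24.0, k = 6.40 × 10⁻⁴ s⁻¹)
    2 free catalyst → spent catalyst (k = 0.0730 L mol⁻¹ s⁻¹)
    solid reagent ⇌ partner, rate k4*(cs4 - [partner]) while solid is left; crystals form when [partner] > cs4 (solubility = 2.00 mM, k = 4.40 × 10⁻⁴ s⁻¹)
    partner + free catalyst + right-handed substrate → free catalyst + right-handed product (k = 3.30 L² mol⁻² s⁻¹)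

At 12.0 h this flask holds free catalyst 14.9 % of the catalyst charged, beside spent catalyst 84.5 % and precatalyst 0.640 %. Put to use on the 72 % of left-handed substrate left in this flask, s gives 93.7 % of the right-handed substrate against the 94 % found. In the neighbour flask with 0.25 mM of precatalyst, 84 % of left-handed substrate left gives by s 96.6 % of the right-handed substrate, against 97 % found, and so an eP of 64.9 %, where that neighbour flask shows 63.9 %.

The numbers in the tables are calculated from invented constants; scatter was added.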